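# Proposed synthesis of CNP0261832.1 through a rhodium (5+2) cycloaddition of a silylene-bridged siloxyvinylcyclopropane

Atom numbering used throughout: seven-membered ring C1 (anisoyloxy carbon), C2, C3 (methyl-bearing), C4, C5 (carbinol), C6 (quaternary), C10 (ring-fusion CH); five-membered ring C6, C7 (acetoxy carbon), C8, C9 (isopropyl carbinol), C10. "β" is the face of the C10 hydrogen.

## Structural features

The target is a trans-fused bicyclo[5.3.0]decene: a cycloheptene (C1–C6, C10) and a cyclopentane (C6–C10) share the C6–C10 bond. It has six stereocentres, C5, C6, C7 on one side of the junction and C9, C10, C1 on the other. C6 is quaternary (angular methyl) and C9 is a fully substituted carbinol carrying isopropyl. The C6 methyl, the C9 hydroxyl and the C5 hydroxyl lie on the α face; the C10 hydrogen, the C1 anisoate, the C7 acetate and the isopropyl group lie on the β face. Four oxygens are in four different states (free allylic secondary, free tertiary, acetate, anisoate) and must be told apart. The fragile points are the C5 allylic alcohol, the esters, and the C9 carbinol, which becomes a β-hydroxy ketone (elimination toward C10, retro-aldol) whenever C1 is a ketone; the C2 methylene becomes doubly activated if a C1 ketone coexists with the C3=C4–C5=O enone. The real difficulty is the quaternary C6, flanked on three sides by oxygenated carbons, together with the C9 carbinol. The key step uses the 1,5-relation of the C1 and C5 oxygens: C6–C5–C4–C3–C2 (oxygen on C5, methyl on C3) is read as the silyl enol ether of a methylcyclopropyl ketone, C10–C1 (oxygen on C1) as an alkoxyalkyne, and C7–C8–C9 as the tether, so that C6–C10 and C1–C2 close the five- and seven-membered rings together.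

## Logic of the disconnections

24 ⇒ 23. The C5–H bond is cut (hydride on an enone). C5 is the last stereocentre and its hydroxyl is the only free secondary alcohol of the target, so making it last removes any need to tell it from the C1 and C7 oxygens. The forward step must be 1,2-selective, come from the β face (anti to the angular methyl) and spare two esters.

23 ⇒ 20. The C3=C4 unsaturation is removed. Because C6 is quaternary the C5 ketone can enolise only toward C4, so the position of the alkene is automatic. The dehydrogenation comes after C1 has been reduced and acylated, so that a C1 ketone never sits next to the enone. The step must tolerate two esters and a tertiary alcohol.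

20 ⇒ 19 ⇒ 18 ⇒ 17. The anisoyl C–O bond, the C1–H bond and the acetyl C–O bond are cut in that order. At each stage only one site can react: in 17 the only secondary alcohol is at C7, in 18 only the C1 ketone has a β-hydroxyl (on C9) to deliver hydride, and in 19 the only secondary alcohol is at C1. This leads back to a diketone diol without esters; the demand is an internally delivered reduction that sets C1.

17 ⇒ 16. The C10–H bond and all masking groups are cut (ethyl enol ether at C1, silylene across O5 and O7, silyl ether on O9). One acidic fluoride treatment releases all of them. The forward step must leave C10 trans to the angular methyl and must not eliminate the C9 oxygen.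

16 ⇒ 15 (key step). C6–C10 and C1–C2 are cut. Both rings, the quaternary carbon and the 1,5-dioxygen pattern then come from one open chain. The forward step must accept a fully substituted enol ether and an alkoxyalkyne, cleave the unsubstituted cyclopropane bond and attack the correct face of C6.

15 ⇒ 14. The two Si–O bonds of the silylene are cut. A single silicon atom protects O7, masks the C5 ketone as the enol ether the cycloaddition needs, fixes the enol geometry and decides the face of C6. The precursor is a plain aldol; enolisation must go toward C6 (C4 is a cyclopropane CH) and the ynol ether must survive a silyl triflate.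

14 ⇒ 2 + 11. The C6–C7 bond is cut (aldol). The route becomes convergent; C7 is set by the reagent and the C6 configuration is immaterial. The aldehyde is racemic at C9, so the step also has to deliver separable C9 epimers; no credible asymmetric alkynylation of an enolisable ketone was found, and this is the price.

11 ⇒ 10 ⇒ 6 + 7 and 6 ⇒ 3 + 4. The C7 oxidation level, the C8–C9 bond with the O–Si bond, and the C9–C10 bond are cut. A β-keto ester would simply be deprotonated by an acetylide, so the polarity is reversed: the acetylide is acylated and the acetate enolate is added to the ynone. The demands are 1,2-addition to a push–pull ynone and strictly non-acidic handling.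

2 ⇒ 1. The C5–ethyl bond is cut (organolithium on a carboxylate), one step from the acid.

## Other disconnections considered

Alternative 1: The cut deletes C4 (bonds C3–C4 and C4–C5). The precursor is the six-membered ketone A1, a trans-hydrindanone already carrying anisoate, acetate and the silylated C9 carbinol, used as its trimethylsilyl enol ether A2. Cyclopropanation with Et2Zn/CH2I2 and opening of the siloxycyclopropane with FeCl3, then NaOAc, would give the enone A3.
- In favour: the ring enlargement is a known sequence, and it is regiospecific because C6 is quaternary. A3 is the same compound as 22 of the chosen route, so the endgame is identical. On precedent for the ring-forming event and on placement of the C3=C4 alkene this alternative is the equal or the better.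
- Against: every stereocentre and three differentiated oxygens must already be on A1; FeCl3 meets a tertiary silyl ether; the cyclopropanation has to occur at a tetrasubstituted enol ether beside the quaternary carbon; and A1 itself needs a long linear sequence.
- Comparison: it solves only ring size, through a stepwise one-electron fragmentation, and spends three operations on one carbon. The chosen plan makes two rings and the quaternary carbon in one metal-templated step, with less precedent.

Alternative 2: The cut is C8–C9. Rh2(OAc)4 would decompose the diazoketone A4 and the carbenoid carbon C8 would insert into the ether-activated C9–H bond with retention to give cyclopentanone A5.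
- In favour: C9 becomes a fully substituted carbinol from a secondary silyl ether that is easy to obtain as one enantiomer. On control of C9 this alternative is better than the chosen plan, which separates C9 epimers.
- Against: only the five-membered ring is formed. A4 must already hold the quaternary C6 and C10 in an open chain. Insertion into the isopropyl methine is a possible competitor. The C7 ketone must later be reduced to the β-alcohol on the face of the angular methyl, and the whole seven-membered ring is still to be built from the ester and the pivalate arm.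
- Comparison: mechanistically cleaner and well precedented, but much less convergent and clearly longer.

Alternative 3: The cuts are C6–CH3 and C10–C1. Me2CuLi would add to enone A6 anti to the C7 silyl ether and the zinc enolate (ZnCl2) would attack aldehyde A7 through C10 to give the aldol adduct A8.
- In favour: three components are joined in one flask, and the vinyl iodide for a later chromium-mediated closure is brought in. The methyl/O7 trans relation, which in the chosen plan needs the silylene device, follows from well-documented substrate control. On that relation and on precedent this alternative is the equal or the better.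
- Against: no ring closes. C9 is left as an enolisable, hindered ketone to which isopropyl must be added with uncertain face selectivity. C1 depends on aldol control, and the seven-membered ring needs a separate closure that raises its own question at C5.
- Comparison: each step is safer, but there are more of them; the chosen plan is shorter and concentrates its risk in one step.

Key step: step 7

Remark on the chemistry (assumption): the (Z)-enolate made with (+)-diisopinocampheylboron triflate (from (−)-α-pinene) is taken to add to the Re face of an aldehyde, opposite to the (−)-reagent; if the sense is the reverse, the antipodal reagent is used and nothing else changes.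

## Route

Step 1
Reactants: 1 (1R,2R)-2-methylcyclopropane-1-carboxylic acid
Product: 2 1-[(1R,2R)-2-methylcyclopropyl]propan-1-one
Conditions: EtLi (2.2 equiv), Et2O, −78 → 0 °C; aq. NH4Cl
Reagents that add atoms: ethyllithium, [Li]CC
Why: Addition of an organolithium to a lithium carboxylate stops at the ketone because the dilithio gem-diolate survives until work-up. The cyclopropane centres are not touched; a single enantiomer is used so that every later intermediate is one diastereomer, although C3 and C4 are erased in the end.

Step 2
Reactants: 3 N-methoxy-N,2-dimethylpropanamide; 4 ethoxyethyne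
Product: 6 1-ethoxy-4-methylpent-1-yn-3-one, via lithium ethoxyacetylide 5 (not isolated)
Conditions: n-BuLi, THF, −78 °C; then 3, −78 → −30 °C; pH 7 buffer
Reagents that add atoms: none
Why: Acylation of a lithium acetylide by a Weinreb amide stops at the ketone through the chelated tetrahedral intermediate. This forms C9–C10 without exposing an acetylide to an acidic β-keto ester; the ynone is worked up neutral and used at once.

Step 3
Reactants: 6 1-ethoxy-4-methylpent-1-yn-3-one; 7 ethyl acetate
Product: 10 rac-ethyl 5-ethoxy-3-(propan-2-yl)-3-[(triethylsilyl)oxy]pent-4-ynoate, via lithium enolate of ethyl acetate 8 (not isolated), via lithium alkoxide adduct 9 (not isolated)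
Conditions: LiN(i-Pr)2, 7, THF, −78 °C; 6; then Et3SiOTf, −78 → −40 °C
Reagents that add atoms: triethylsilyl trifluoromethanesulfonate, CC[Si](CC)(CC)OS(=O)(=O)C(F)(F)F
Why: Acetate aldol addition to a ketone: a hard lithium enolate should add 1,2 to the alkynylogous ester, as it does to vinylogous esters. The tertiary alkoxide is silylated in the same flask, so the free ethoxyethynyl carbinol (prone to Meyer–Schuster rearrangement) is never handled. C9 is formed racemic and is resolved in step 5.

Step 4
Reactants: 10 rac-ethyl 5-ethoxy-3-(propan-2-yl)-3-[(triethylsilyl)oxy]pent-4-ynoate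
Product: 11 rac-5-ethoxy-3-(propan-2-yl)-3-[(triethylsilyl)oxy]pent-4-ynal
Conditions: i-Bu2AlH, CH2Cl2, −78 °C; Rochelle salt
Reagents that add atoms: none
Why: Partial reduction of an ester to the aldehyde at low temperature; the non-acidic conditions spare the ynol ether and the tertiary silyl ether.

Step 5
Reactants: 2 1-[(1R,2R)-2-methylcyclopropyl]propan-1-one; 11 rac-5-ethoxy-3-(propan-2-yl)-3-[(triethylsilyl)oxy]pent-4-ynal
Product: 14 (2R,3S,5R)-7-ethoxy-3-hydroxy-2-methyl-1-[(1R,2R)-2-methylcyclopropyl]-5-(propan-2-yl)-5-[(triethylsilyl)oxy]hept-6-yn-1-one (C6 R, C7 S, C9 R), via diisopinocampheylboron (Z)-enolate 12 (not isolated), via boron aldolate 13 (not isolated)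
Conditions: (+)-Ipc2BOTf, i-Pr2NEt, CH2Cl2, −78 °C; rac-11, −78 → −20 °C; H2O2, MeOH, pH 7 buffer, 0 °C; chromatography
Reagents that add atoms: none
Why: Paterson boron aldol: the ketone can enolise only on its ethyl side, the (Z)-enolate gives the syn adduct, and the boron ligands should direct attack to the Re face of the aldehyde, which sets C7 as S. Because the aldehyde is racemic and the ketone is one enantiomer, the two C9 series are diastereomers (1,3-anti wanted, 1,3-syn unwanted) and should separate on silica. C6 is erased in step 6.

Step 6
Reactants: 14 aldol adduct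
Product: 15 (4S)-4-[(2R)-4-ethoxy-2-(propan-2-yl)-2-[(triethylsilyl)oxy]but-3-yn-1-yl]-5-methyl-6-[(1R,2R)-2-methylcyclopropyl]-2,2-di(propan-2-yl)-4H-1,3,2-dioxasiline (C7 in the ring as position 4, C6=C5 as the ring alkene)
Conditions: i-Pr2Si(OTf)2, Et3N, CH2Cl2, −78 °C → rt
Reagents that add atoms: di(propan-2-yl)silanediyl bis(trifluoromethanesulfonate), CC(C)[Si](OS(=O)(=O)C(F)(F)F)(OS(=O)(=O)C(F)(F)F)C(C)C
Why: Silylation of the alcohol by a silyl bis-triflate, then intramolecular O-silylation of the ketone and deprotonation at C6 (soft enolisation; C4 cannot enolise). This closes a six-membered cyclic silyl enol ether in one step and fixes O7 cis to O5 on the double bond.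

Step 7
Reactants: 15 silylene-bridged siloxyvinylcyclopropane with tethered ethoxyalkyne
Product: 16 tricyclic bis(enol ether): bicyclo[5.3.0]deca-1(10),4-diene with ethoxy on C1, C1=C10, C5=C4 enol ether, the di(propan-2-yl)silylene bridging O5 and O7, triethylsilyloxy and isopropyl on C9, methyl on C6 (α) and on C3
Conditions: [Rh(CO)2Cl]2 (5 mol%), toluene (0.01 M), 70 °C
Reagents that add atoms: none
Why: Proposed new method: monovalent rhodium should bind the siloxyvinylcyclopropane, cleave the less hindered C4–C2 bond (the trans methyl on C3 screens C4–C3) to an allyl–alkyl rhodacycle, take up the tethered alkoxyalkyne with formation of C6–C10, and release the product by C2–C1 reductive elimination. The closest known reaction type is the rhodium-catalysed intramolecular (5+2) cycloaddition of alkyne-tethered vinylcyclopropanes, documented for trisubstituted alkenes that give quaternary carbons and for heteroatom-substituted alkynes such as ynamides, but not for a fully substituted silyl enol ether combined with an alkoxyalkyne. The five-membered ring closes in a 5-exo sense through the three-atom tether C7–C8–C9, and the seven-membered ring closes by reductive elimination from the eight-membered rhodacycle. C6, the only new stereocentre, is fixed by the silylene ring: O7 lies in the plane of the enol ether, C8 is pseudo-axial on C7 and can deliver the alkyne only to its own face, so C5 and O7 finish cis on the cyclopentane and the methyl trans to O7, as in the target. With two separate silyl ethers, allylic strain would place H7 rather than O7 beside C5 and should favour the C6 epimer; this is why the precursor carries the bridge. The ring also locks the enol geometry with the tether trans to the cyclopropane, the arrangement the rhodacycle needs, and C3 is carried through unchanged and erased in step 12. Chemoselectivity against acid-type chemistry of the ynol ether (ketenium formation, loss of the C9 oxygen) is sought with a neutral chloride-bridged catalyst, a non-polar solvent, the silylated C9 oxygen and a temperature below that of ethylene loss from the ethyl ynol ether.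

Step 8
Reactants: 16 tricyclic bis(enol ether)
Product: 17 diketone diol: 7β,9α-dihydroxy-3,6α-dimethyl-9β-(propan-2-yl)-10β-H-bicyclo[5.3.0]decane-1,5-dione
Conditions: HF (48% aq.), MeCN, 0 °C → rt
Reagents that add atoms: water, O
Why: Acid hydrolysis of the ethyl enol ether (protonation at C10) and fluoride cleavage of the silylene enol ether and the triethylsilyl ether. C10 is epimerisable beside the C1 ketone and should settle trans to the angular methyl, where C1 is trans to the isopropyl group and cis to the C9 hydroxyl (hydrogen bond to the C1 carbonyl).

Step 9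
Reactants: 17 diketone diol
Product: 18 7β-acetoxy-9α-hydroxy diketone
Conditions: Ac2O, pyridine, DMAP (cat.), CH2Cl2, 0 °C
Reagents that add atoms: acetic anhydride, CC(=O)OC(C)=O
Why: Acylation of the only secondary alcohol; the tertiary C9 hydroxyl does not react under these conditions. With C6 quaternary the β-acetoxy ketone cannot eliminate, and the acetate removes the hydroxyl that could otherwise direct hydride to C5.

Step 10
Reactants: 18 7β-acetoxy-9α-hydroxy diketone
Product: 19 1β,9α-dihydroxy-7β-acetoxy-5-ketone
Conditions: Me4NBH(OAc)3, MeCN–AcOH, −30 °C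
Reagents that add atoms: none
Why: Evans–Saksena hydroxyl-directed reduction: the borohydride is bound by the C9 hydroxyl on the α face and delivers hydride intramolecularly to the α face of C1, giving the 1β-alcohol (1,3-anti diol). The C5 ketone has no free β-hydroxyl and should be left alone.

Step 11
Reactants: 19 1β,9α-dihydroxy-7β-acetoxy-5-ketone
Product: 20 1β-(4-methoxybenzoyloxy)-7β-acetoxy-9α-hydroxy-5-ketone
Conditions: 4-MeOC6H4COCl, pyridine, DMAP, CH2Cl2, rt
Reagents that add atoms: 4-methoxybenzoyl chloride, COc1ccc(cc1)C(Cl)=O
Why: Acylation of the only secondary alcohol; the tertiary alcohol stays free.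

Step 12
Reactants: 20 anisoate acetate ketone
Product: 23 1β-(4-methoxybenzoyloxy)-7β-acetoxy-9α-hydroxy-3-en-5-one, via bis(trimethylsilyl) enol ether 21 (not isolated), via C9 trimethylsilyl ether enone 22 (not isolated)
Conditions: Me3SiOTf, Et3N, CH2Cl2, 0 °C; Pd(OAc)2 (1.2 equiv), MeCN, rt; then 1 M HCl, THF, 0 °C
Reagents that add atoms: none
Why: Saegusa–Ito dehydrogenation: soft enolisation can go only toward C4, the divalent palladium enolate loses the C3 hydrogen by β-hydride elimination to give the C3=C4 enone whatever the C3 configuration, and dilute acid removes the trimethylsilyl group that the tertiary alcohol picked up.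

Step 13
Reactants: 23 enone
Product: 24 target, (1S,5S,6S,7S,9R,10S) in the numbering used here: 1β-(4-methoxybenzoyloxy), 5α-hydroxy, 7β-acetoxy, 9α-hydroxy
Conditions: NaBH4, CeCl3·7H2O, MeOH, −78 °C
Reagents that add atoms: none
Why: Luche 1,2-reduction of the enone; hydride should come from the β face, away from the axial angular methyl on the adjacent quaternary carbon, giving the 5α-alcohol. The two esters should survive the short, cold reaction.

## Compound list

1 | (1R,2R)-2-methylcyclopropane-1-carboxylic acid | O=C(O)[C@@H]1C[C@H]1C | starting material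
2 | 1-[(1R,2R)-2-methylcyclopropyl]propan-1-one | CCC(=O)[C@@H]1C[C@H]1C | intermediate
3 | N-methoxy-N,2-dimethylpropanamide | CC(C)C(=O)N(C)OC | starting material
4 | ethoxyethyne (ethoxyacetylene) | CCOC#C | starting material
5 | lithium ethoxyacetylide | [Li+].[C-]#COCC | intermediate (not isolated)
6 | 1-ethoxy-4-methylpent-1-yn-3-one | CCOC#CC(=O)C(C)C | intermediate
7 | ethyl acetate | CCOC(C)=O | starting material
8 | lithium enolate of ethyl acetate | [Li+].[O-]C(=C)OCC | intermediate (not isolated)
9 | lithium rac-1-ethoxy-5-ethoxy-5-oxo-3-(propan-2-yl)pent-1-yn-3-olate | [Li+].CCOC#CC([O-])(C(C)C)CC(=O)OCC | intermediate (not isolated)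
10 | rac-ethyl 5-ethoxy-3-(propan-2-yl)-3-[(triethylsilyl)oxy]pent-4-ynoate | CCOC#CC(O[Si](CC)(CC)CC)(C(C)C)CC(=O)OCC | intermediate
11 | rac-5-ethoxy-3-(propan-2-yl)-3-[(triethylsilyl)oxy]pent-4-ynal | CCOC#CC(O[Si](CC)(CC)CC)(C(C)C)CC=O | intermediate
12 | (Z)-1-[(1R,2R)-2-methylcyclopropyl]prop-1-en-1-yl bis[(1S,2R,3S,5S)-isopinocampheyl]borinate | C/C=C(/[C@@H]1C[C@H]1C)OB([C@H]2C[C@H]3C[C@@H]([C@@H]2C)C3(C)C)[C@H]4C[C@H]5C[C@@H]([C@@H]4C)C5(C)C | intermediate (not isolated)
13 | O7-bis(isopinocampheyl)boryl aldolate of 14 | CCOC#C[C@](O[Si](CC)(CC)CC)(C(C)C)C[C@H](OB([C@H]2C[C@H]3C[C@@H]([C@@H]2C)C3(C)C)[C@H]4C[C@H]5C[C@@H]([C@@H]4C)C5(C)C)[C@@H](C)C(=O)[C@@H]1C[C@H]1C | intermediate (not isolated)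
14 | (2R,3S,5R)-7-ethoxy-3-hydroxy-2-methyl-1-[(1R,2R)-2-methylcyclopropyl]-5-(propan-2-yl)-5-[(triethylsilyl)oxy]hept-6-yn-1-one | CCOC#C[C@](O[Si](CC)(CC)CC)(C(C)C)C[C@H](O)[C@@H](C)C(=O)[C@@H]1C[C@H]1C | intermediate
15 | (4S)-4-[(2R)-4-ethoxy-2-(propan-2-yl)-2-[(triethylsilyl)oxy]but-3-yn-1-yl]-5-methyl-6-[(1R,2R)-2-methylcyclopropyl]-2,2-di(propan-2-yl)-4H-1,3,2-dioxasiline | CCOC#C[C@](O[Si](CC)(CC)CC)(C(C)C)C[C@@H]1O[Si](C(C)C)(C(C)C)OC([C@@H]2C[C@H]2C)=C1C | intermediate
16 | tricyclic bis(enol ether) cycloadduct (C1 ethoxy enol ether, O5/O7 silylene, C9 triethylsilyl ether) | CCOC1=C2[C@](O[Si](CC)(CC)CC)(C(C)C)C[C@@H]3O[Si](C(C)C)(C(C)C)OC(=C[C@H](C)C1)[C@]23C | intermediate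
17 | 7β,9α-dihydroxy-3,6α-dimethyl-9β-(propan-2-yl)-10β-H-bicyclo[5.3.0]decane-1,5-dione | O=C1C[C@@H](C)CC(=O)[C@@]2(C)[C@@H](O)C[C@@](O)(C(C)C)[C@H]12 | intermediate
18 | 7β-acetate of 17 | O=C1C[C@@H](C)CC(=O)[C@@]2(C)[C@@H](OC(C)=O)C[C@@](O)(C(C)C)[C@H]12 | intermediate
19 | 1β-alcohol from 18 | O[C@H]1C[C@@H](C)CC(=O)[C@@]2(C)[C@@H](OC(C)=O)C[C@@](O)(C(C)C)[C@H]12 | intermediate
20 | 1β-(4-methoxybenzoate) of 19 | COc1ccc(cc1)C(=O)O[C@H]1C[C@@H](C)CC(=O)[C@@]2(C)[C@@H](OC(C)=O)C[C@@](O)(C(C)C)[C@H]12 | intermediate
21 | C5 trimethylsilyl enol ether, C9 trimethylsilyl ether of 20 | COc1ccc(cc1)C(=O)O[C@H]1C[C@@H](C)C=C(O[Si](C)(C)C)[C@@]2(C)[C@@H](OC(C)=O)C[C@@](O[Si](C)(C)C)(C(C)C)[C@H]12 | intermediate (not isolated)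
22 | C3=C4 enone with C9 trimethylsilyl ether | COc1ccc(cc1)C(=O)O[C@H]1CC(C)=CC(=O)[C@@]2(C)[C@@H](OC(C)=O)C[C@@](O[Si](C)(C)C)(C(C)C)[C@H]12 | intermediate (not isolated)
23 | C3=C4 enone with free C9 hydroxyl | COc1ccc(cc1)C(=O)O[C@H]1CC(C)=CC(=O)[C@@]2(C)[C@@H](OC(C)=O)C[C@@](O)(C(C)C)[C@H]12 | intermediate
24 | CNP0261832.1 | COc1ccc(C(=O)O[C@H]2CC(C)=C[C@H](O)[C@@]3(C)[C@@H](OC(C)=O)C[C@@](O)(C(C)C)[C@H]23)cc1 | target

## Step count and least certain steps

Total: 13 steps. Longest linear sequence: 12 steps (steps 2–13, from 3 and 4); step 1 is the side branch.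

Step 7 (key step). The catalyst may fail to turn over at the congested, fully substituted enol ether. The alkoxyalkyne may be diverted into ketenium or ionisation chemistry, and cleavage of the substituted cyclopropane bond would misplace the methyl group. The fallback uses only known reaction types and closes the rings one after the other; it sets out from 14 and comes back at 17.
- Dilute aqueous oxalic acid hydrates the ynol ether to the ethyl ester keto alcohol F1.
- The conditions of step 6 give the cyclic silyl enol ether ester F2.
- The ester is converted into its ketene silyl acetal (LiN(i-Pr)2, Me3SiCl) and coupled oxidatively with the cyclic enol silane, using (NH4)2Ce(NO3)6 (tetravalent cerium) buffered with NaHCO3. This forms C6–C10 under the same ring-enforced facial control; aqueous HF then gives the cyclopentane diol keto ester F3.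
- Me3SiI with hexamethyldisilazane opens the cyclopropyl ketone at its CH2 carbon and silylates the hydroxyls, giving the iodide F4.
- SmI2 with catalytic NiI2 makes C2 acylate the ester (Barbier-type) and closes the seven-membered ring to the silylated diketone equivalent F5; aqueous HF returns 17.
- The sequence is longer and each stage is expected to be lower-yielding, and the site of iodide attack on the cyclopropane is itself uncertain.

Step 3. The enolate may add in a conjugate sense to the push–pull ynone, or 6 may be lost by hydration on handling. The fallback reverses the order of bond formation; it sets out from 4 (through 5) and comes back at 11. Lithium ethoxyacetylide adds 1,2 to commercial 4-methylpent-1-en-3-one and the alkoxide is trapped with Et3SiOTf to give the vinyl carbinol silyl ether F6. Hydroboration with 9-borabicyclo[3.3.1]nonane and NaBO3 oxidation give the primary alcohol F7, and Dess–Martin oxidation gives 11.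

Step 5. Reagent control may be incomplete, or the two C9 series may not separate, because the aldehyde enters as a racemate. The fallback moves the resolution before the coupling; it sets out from 10 and comes back at 14. Preparative chromatography of 10 on a chiral stationary phase gives the (R)-ester F8, i-Bu2AlH gives the (R)-aldehyde F9, and the aldol of step 5 then gives 14 as one diastereomer.

Step 8. Acid may eliminate the tertiary C9 hydroxyl toward C10 (or the ring may open by retro-aldol) while two β-hydroxy ketones are exposed together, and C10 may not equilibrate fully. The fallback stages the unmasking; it sets out from 16 and comes back at 20.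
- Cold dilute HCl in wet THF hydrolyses only the ethyl enol ether and the triethylsilyl ether, giving the C1 ketone with intact silylene F10.
- Me4NBH(OAc)3 gives the 1β-alcohol F11, and anisoylation gives the silylene anisoate F12.
- HF·pyridine releases the hydroxy ketone anisoate F13, and acetylation gives 20.

Step 10. Ligand exchange at the hindered tertiary hydroxyl may be slow, so that undirected hydride attacks the exposed β face and gives the wrong C1 epimer. The fallback accepts that epimer and inverts it; it sets out from 18 and comes back at 20. Chelation-controlled reduction with Zn(BH4)2 gives the 1α-alcohol F14 (1,3-syn), and Mitsunobu esterification with 4-methoxybenzoic acid (PPh3, diisopropyl azodicarboxylate) inverts C1 and installs the anisoate in one step.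

Step 13. Facial selectivity may be poor if the β-oriented C7 acetate screens the β face as much as the angular methyl screens the α face. The fallback replaces substrate control by reagent control; it sets out from 23 and comes back at 24. The enone is reduced with catecholborane and the matching enantiomer of the B-methyl oxazaborolidine (Corey–Bakshi–Shibata) catalyst; no new compound is formed.

## Further compounds

F1 | step 7 | ethyl (3S,5S,6R)-5-hydroxy-6-methyl-7-[(1R,2R)-2-methylcyclopropyl]-7-oxo-3-(propan-2-yl)-3-[(triethylsilyl)oxy]heptanoate | CCOC(=O)C[C@](O[Si](CC)(CC)CC)(C(C)C)C[C@H](O)[C@@H](C)C(=O)[C@@H]1C[C@H]1C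
F2 | step 7 | cyclic di(propan-2-yl)silylene enol ether of F1 | CCOC(=O)C[C@](O[Si](CC)(CC)CC)(C(C)C)C[C@@H]1O[Si](C(C)C)(C(C)C)OC([C@@H]2C[C@H]2C)=C1C
F3 | step 7 | ethyl 3,5-dihydroxy-2-methyl-2-[(1R,2R)-2-methylcyclopropanecarbonyl]-5-(propan-2-yl)cyclopentane-1-carboxylate (C6–C10 bond formed) | CCOC(=O)[C@H]1[C@](O)(C(C)C)C[C@H](O)[C@]1(C)C(=O)[C@@H]1C[C@H]1C
F4 | step 7 | ring-opened iodide: C5 trimethylsilyl enol ether, C2 iodide, bis(trimethylsilyl) ether of F3 | CCOC(=O)[C@H]1[C@](O[Si](C)(C)C)(C(C)C)C[C@H](O[Si](C)(C)C)[C@]1(C)C(O[Si](C)(C)C)=C[C@H](C)CI
F5 | step 7 | bicyclic C1 ketone with C5 trimethylsilyl enol ether and C7, C9 trimethylsilyl ethers | O=C1C[C@@H](C)C=C(O[Si](C)(C)C)[C@@]2(C)[C@@H](O[Si](C)(C)C)C[C@@](O[Si](C)(C)C)(C(C)C)[C@H]12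
F6 | step 3 | rac-triethyl{[1-ethoxy-3-(propan-2-yl)pent-4-en-1-yn-3-yl]oxy}silane | CCOC#CC(O[Si](CC)(CC)CC)(C(C)C)C=C
F7 | step 3 | rac-5-ethoxy-3-(propan-2-yl)-3-[(triethylsilyl)oxy]pent-4-yn-1-ol | CCOC#CC(O[Si](CC)(CC)CC)(C(C)C)CCO
F8 | step 5 | ethyl (3R)-5-ethoxy-3-(propan-2-yl)-3-[(triethylsilyl)oxy]pent-4-ynoate | CCOC#C[C@](O[Si](CC)(CC)CC)(C(C)C)CC(=O)OCC
F9 | step 5 | (3R)-5-ethoxy-3-(propan-2-yl)-3-[(triethylsilyl)oxy]pent-4-ynal | CCOC#C[C@](O[Si](CC)(CC)CC)(C(C)C)CC=O
F10 | step 8 | tricyclic C1 ketone with O5/O7 silylene enol ether and free C9 hydroxyl | O=C1C[C@@H](C)C=C2O[Si](C(C)C)(C(C)C)O[C@H]3C[C@@](O)(C(C)C)[C@H]1[C@@]23C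
F11 | step 8 | 1β-alcohol from F10 | O[C@H]1C[C@@H](C)C=C2O[Si](C(C)C)(C(C)C)O[C@H]3C[C@@](O)(C(C)C)[C@H]1[C@@]23C
F12 | step 8 | 1β-(4-methoxybenzoate) of F11 | COc1ccc(cc1)C(=O)O[C@H]1C[C@@H](C)C=C2O[Si](C(C)C)(C(C)C)O[C@H]3C[C@@](O)(C(C)C)[C@H]1[C@@]23C
F13 | step 8 | 1β-(4-methoxybenzoyloxy)-7β,9α-dihydroxy-5-ketone | COc1ccc(cc1)C(=O)O[C@H]1C[C@@H](C)CC(=O)[C@@]2(C)[C@@H](O)C[C@@](O)(C(C)C)[C@H]12
F14 | step 10 | 1α-alcohol, C1 epimer of 19 | O[C@@H]1C[C@@H](C)CC(=O)[C@@]2(C)[C@@H](OC(C)=O)C[C@@](O)(C(C)C)[C@H]12
F0 | step 13 | none | none
A1 | alternative 1 | trans-hydrindanone with C1 anisoate, C7 acetate, C9 trimethylsilyl ether (C4 absent) | COc1ccc(C(=O)O[C@H]2CC(C)C(=O)[C@@]3(C)[C@@H](OC(C)=O)C[C@@](O[Si](C)(C)C)(C(C)C)[C@H]23)cc1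
A2 | alternative 1 | trimethylsilyl enol ether of A1 (C5=C3) | COc1ccc(C(=O)O[C@H]2CC(C)=C(O[Si](C)(C)C)[C@@]3(C)[C@@H](OC(C)=O)C[C@@](O[Si](C)(C)C)(C(C)C)[C@H]23)cc1
A3 | alternative 1 | ring-enlarged hydroazulenone with the C5 enone | COc1ccc(C(=O)O[C@H]2CC(C)=CC(=O)[C@@]3(C)[C@@H](OC(C)=O)C[C@@](O[Si](C)(C)C)(C(C)C)[C@H]23)cc1
A4 | alternative 2 | diazoketone with C6, C10 and the C9–H silyl ether in place | [N-]=[N+]=CC(=O)[C@](C)(COC(=O)C(C)(C)C)[C@@H](C(=O)OC)[C@H](O[Si](C)(C)C(C)(C)C)C(C)C
A5 | alternative 2 | 3-silyloxy-3-isopropylcyclopentanone from C–H insertion | O=C1C[C@@](O[Si](C)(C)C(C)(C)C)(C(C)C)[C@H](C(=O)OC)[C@@]1(C)COC(=O)C(C)(C)C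
A6 | alternative 3 | 4-[(tert-butyldimethylsilyl)oxy]-3-{[(4-methoxybenzyl)oxy]methyl}cyclopent-2-en-1-one | O=C1C=C(COCc2ccc(OC)cc2)[C@@H](O[Si](C)(C)C(C)(C)C)C1
A7 | alternative 3 | (Z)-4-iodo-3-methylbut-3-enal | O=CC/C(C)=C\I
A8 | alternative 3 | tetrasubstituted cyclopentanone aldol adduct | O=C1C[C@H](O[Si](C)(C)C(C)(C)C)[C@](C)(COCc2ccc(OC)cc2)[C@H]1[C@@H](O)C/C(C)=C\I
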